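**Plan**

- Retrosynthesis: the C4 and C6 ester C–O bonds and the lactone bond C16–O(C3) are cut first. The 6-oxygen/7-methylene pair is traced to a Z C6=C7 olefin, the C11 carbinol to a ketone, and C16 to an isopropenyl CH2. The cyclohexane is cut at C12–C13 and C1–C14 (Diels–Alder of a C1=C10–C11=C12 diene with methyl vinyl ketone). C9–O and C8–C9 are then cut together.
- Enabling feature: the ether oxygen bridging C2 and C9 is bonded to C9, C9 carries C8, C8 is allylic to C7=C6, and C10 can be a ketone. The array O–C9(C10=O)–C8–C7=C6 is the retron of a [2,3]-shift of a cyclic allylic oxonium ylide. Undoing it re-forms O–C6 and contracts the oxonane (O, C2–C9) to a tetrahydropyran (O, C2–C6) carrying a diazoketone arm (C1, C10, C9) on C2.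
- Forward order: δ-lactone → tetrahydropyran → tetrahydrofuranone ring and oxonene in one step (oxabicyclo[6.2.1]undecenone) → cyclohexane by Diels–Alder → seven-membered lactone → esters.
- Stereochemistry: C6 of the tetrahydropyran comes from a Brown allylboration. C4, C3 and C2 are relayed from it in the six-membered ring (trans oxa-Michael addition, enolate oxidation anti to O4, axial hydride). C9 follows from C2 in the key step. C1, C14 and C10 come from an exo-face Diels–Alder reaction plus equilibration, C11 from Grignard addition anti to C9, C15 from hydroboration, and C6 from exo epoxidation followed by Mitsunobu inversion.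

Key step: step 11

Remark on numbering: O1 is the ether oxygen between C2 and C9; C2–C9 are the oxonane carbons (C3 methyl carbinol, C4 octanoate, C6 butanoate, C7 methylene); C10 (next to C9) and C1 complete the tetrahydrofuran; C11–C14 complete the cyclohexane (C11 next to C10, C14 next to C1); C15 is the methine on C14 and C16 the lactone carbonyl. The target is (1S,2S,3S,4R,6R,9S,10R,11R,14R,15R). PMB = 4-methoxybenzyl, TBS = tert-butyldimethylsilyl.

Assumption: peroxy-acid attack on the Z C6=C7 olefin of the bridged oxonene is taken to occur from the exo face, anti to the C3 oxygen; the C6 configuration is therefore corrected by inversion in step 22.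

**Route**

Step 1
Reactants: 1 methacrolein; 2 (−)-B-allyldiisopinocampheylborane
Product: 4 (S)-2-methylhexa-1,5-dien-3-ol, via borinate 3 (not isolated)
Conditions: Et2O, −78 °C; then NaOH, H2O2, 0 °C to rt
Reagents that add atoms: none
Why: Brown asymmetric allylboration through a chair six-membered transition state, in which the isopinocampheyl groups derived from (+)-α-pinene direct the allyl group to the Si face of the aldehyde and set the carbinol centre (later C6 of the tetrahydropyran) as S.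

Step 2
Reactants: 4 (S)-2-methylhexa-1,5-dien-3-ol; 5 acryloyl chloride
Product: 6 (S)-2-methylhexa-1,5-dien-3-yl acrylate
Conditions: Et3N, DMAP (cat.), CH2Cl2, 0 °C
Reagents that add atoms: none
Why: O-acylation of a secondary alcohol by an acid chloride (nucleophilic acyl substitution), which leaves the stereocentre untouched.

Step 3
Reactants: 6 acrylate ester
Product: 7 (S)-6-(prop-1-en-2-yl)-5,6-dihydro-2H-pyran-2-one
Conditions: second-generation Grubbs catalyst RuCl2(=CHPh)(PCy3)(H2IMes) (5 mol%), CH2Cl2, 40 °C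
Reagents that add atoms: none
Why: ring-closing metathesis of the acrylate with the monosubstituted olefin closes the six-membered unsaturated lactone with loss of ethene, while the hindered isopropenyl group could only give a four-membered or a tetrasubstituted five-membered ring and stays out.

Step 4
Reactants: 7 unsaturated lactone
Product: 8 (4R,6S)-4-(PMB-oxy)-6-(prop-1-en-2-yl)oxan-2-one
Conditions: 4-methoxybenzyl alcohol (excess), NaH (cat.), THF, −20 °C; AcOH quench
Reagents that add atoms: 4-methoxybenzyl alcohol, COc1ccc(CO)cc1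
Why: alkoxide oxa-Michael addition to the unsaturated δ-lactone, in which axial attack on the half-chair anti to the pseudo-equatorial C6 substituent places the new C4 ether trans to the isopropenyl group (4R).

Step 5
Reactants: 8 PMB-oxy lactone
Product: 10 (3S,4R,6S)-3-methyl-4-(PMB-oxy)-6-(prop-1-en-2-yl)oxan-2-one, via lithium enolate 9 (not isolated)
Conditions: LiN(iPr)2, THF, −78 °C; then MeI
Reagents that add atoms: iodomethane, CI
Why: lactone enolate alkylation held at −78 °C to suppress β-elimination of the ether, with MeI entering anti to the C4 ether; the configuration of this centre is erased again in step 6.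

Step 6
Reactants: 10 methyl lactone
Product: 12 (3S,4R,6S)-3-hydroxy-3-methyl-4-(PMB-oxy)-6-(prop-1-en-2-yl)oxan-2-one, via potassium enolate 11 (not isolated)
Conditions: KN(SiMe3)2, THF, −78 °C; then 2-(phenylsulfonyl)-3-phenyloxaziridine
Reagents that add atoms: 2-(phenylsulfonyl)-3-phenyloxaziridine, O=S(=O)(c1ccccc1)N1OC1c1ccccc1
Why: Davis enolate oxidation, in which the oxaziridine attacks the tetrasubstituted enolate on the face anti to the pseudo-axial C4 ether and sets the tertiary carbinol C3 as S with its oxygen trans to O4.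

Step 7
Reactants: 12 hydroxy lactone
Product: 13 (3S,4R,6S)-3-(TBS-oxy)-3-methyl-4-(PMB-oxy)-6-(prop-1-en-2-yl)oxan-2-one
Conditions: TBSOTf, 2,6-lutidine, CH2Cl2, 0 °C to rt
Reagents that add atoms: tert-butyldimethylsilyl trifluoromethanesulfonate, CC(C)(C)[Si](C)(C)OS(=O)(=O)C(F)(F)F
Why: silyl triflate silylation of a hindered tertiary alcohol, which later keeps the carbenoid away from a free O–H bond.

Step 8
Reactants: 13 silyloxy lactone; 14 ethyl acetate
Product: 16 ethyl 2-[(2S,3S,4R,6S)-3-(TBS-oxy)-3-methyl-4-(PMB-oxy)-6-(prop-1-en-2-yl)oxan-2-yl]acetate, via lactol 15 (not isolated)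
Conditions: LiN(iPr)2, 14, THF, −78 °C, then 13; crude lactol: Et3SiH, BF3·OEt2, CH2Cl2, −78 to −40 °C
Reagents that add atoms: none
Why: Claisen-type addition of the ester enolate to the non-enolisable lactone stops at the lactol, and ionic reduction of the derived oxocarbenium ion delivers hydride axially, anti to the C3 silyloxy group, so that the acetate arm at C2 (2S) is equatorial and cis to the C6 isopropenyl group.

Step 9
Reactants: 16 tetrahydropyran ester
Product: 17 2-[(2S,3S,4R,6S)-3-(TBS-oxy)-3-methyl-4-(PMB-oxy)-6-(prop-1-en-2-yl)oxan-2-yl]acetic acid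
Conditions: LiOH, THF/MeOH/H2O, rt; then dilute HCl to pH 4
Reagents that add atoms: lithium hydroxide, [Li+].[OH-]
Why: saponification of the ethyl ester, which leaves the silyl and benzyl ethers intact.

Step 10
Reactants: 17 tetrahydropyran acid
Product: 19 1-diazo-3-[(2S,3S,4R,6S)-3-(TBS-oxy)-3-methyl-4-(PMB-oxy)-6-(prop-1-en-2-yl)oxan-2-yl]propan-2-one, via mixed anhydride 18 (not isolated)
Conditions: iBuOCOCl, Et3N, Et2O, 0 °C; then CH2N2, Et2O, 0 °C to rt
Reagents that add atoms: diazomethane, C=[N+]=[N-]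
Why: acylation of diazomethane by the mixed carbonic anhydride (Arndt–Eistert-type diazoketone synthesis), mild enough for the silyl and PMB ethers.

Step 11
Reactants: 19 diazoketone
Product: 21 (1S,2S,3R,5Z,8S)-2-(TBS-oxy)-3-(PMB-oxy)-2,6-dimethyl-11-oxabicyclo[6.2.1]undec-5-en-9-one, via oxonium ylide 20 (not isolated)
Conditions: Cu(CF3COCHCOCF3)2 [Cu(hfacac)2] (5 mol%), CH2Cl2, reflux, slow addition of 19
Reagents that add atoms: none
Why: Loss of N2 from 19 on the copper catalyst gives an electrophilic carbenoid at C9 that is captured by a lone pair of the tetrahydropyran oxygen, closing the five-membered oxonium ylide 20 (C9–O bond), which rearranges at once by a concerted suprafacial [2,3]-sigmatropic shift that joins C9 to the terminal isopropenyl carbon C8, breaks O–C6 and moves the double bond to C6=C7. The closest known reaction type is the copper- or rhodium-catalysed oxonium ylide formation/[2,3]-rearrangement of diazoketones tethered to cyclic allylic ethers, used for ring expansion to bridged medium-ring ethers. The tetrahydrofuran-3-one ring (O, C9, C10, C1, C2) closes in a 5-exo sense by attack of the ether oxygen on the carbenoid carbon, while the oxonene (O, C2–C9) is not closed by a new ring bond but arises by three-atom ring expansion of the tetrahydropyran through a five-membered envelope transition state. The new stereocentre C9 is controlled by C2, because only the cis-fused ylide can deliver C8 to the face of the ylide carbon on which C6 sits, so H9 ends cis to H2 across the ether bridge (9S); the Z geometry of C6=C7 is the catalyst-dependent preference expected for Cu(hfacac)2. The step needs ylide formation at the ring oxygen in preference to the C3 silyl ether oxygen, the C4 benzylic ether or C–H insertion, and [2,3]- over [1,2]-shift; the five-membered size of ylide 20, the shielded and poorly nucleophilic silyl ether, the low insertion tendency of copper carbenoids and the equatorial isopropenyl group held next to the ylide carbon should secure this.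

Step 12
Reactants: 21 bicyclic ketone
Product: 23 (1S,2S,3R,5Z,8S)-2-(TBS-oxy)-3-(PMB-oxy)-2,6-dimethyl-11-oxabicyclo[6.2.1]undeca-5,9-dien-9-yl trifluoromethanesulfonate, via sodium enolate 22 (not isolated)
Conditions: NaN(SiMe3)2, THF, −78 °C; then PhNTf2
Reagents that add atoms: N-phenylbis(trifluoromethanesulfonimide), O=S(=O)(N(c1ccccc1)S(=O)(=O)C(F)(F)F)C(F)(F)F
Why: kinetic enolisation can only go toward the C1 methylene, since C9 is a bridgehead whose enolate would be a strained bridgehead olefin, and O-sulfonylation gives the C1=C10 enol triflate.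

Step 13
Reactants: 23 enol triflate; 24 tributyl(1-ethoxyvinyl)stannane
Product: 25 (1S,2S,3R,5Z,8S)-9-(1-ethoxyvinyl)-2-(TBS-oxy)-3-(PMB-oxy)-2,6-dimethyl-11-oxabicyclo[6.2.1]undeca-5,9-diene
Conditions: Pd(PPh3)4 (5 mol%), LiCl, THF, reflux
Reagents that add atoms: none
Why: Stille coupling of the enol triflate with the α-ethoxyvinyl stannane on zerovalent palladium installs C11 and C12 as a 2-ethoxy-1,3-diene without touching the other olefin.

Step 14
Reactants: 25 ethoxy diene; 26 methyl vinyl ketone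
Product: 28 tricyclic acetyl enol ether (1S,2S,3S,4R,6Z,9S,14R), via cycloadduct epimer mixture 27 (not isolated)
Conditions: 26 (excess), toluene, 110 °C, sealed tube; then K2CO3, MeOH, rt
Reagents that add atoms: none
Why: Diels–Alder cycloaddition in which the electron-rich terminus C12 bonds to the β-carbon of the enone ("para" regiochemistry) and the dienophile approaches the diene face anti to the six-carbon bridge (C1 set as S), after which K2CO3/MeOH epimerises the enolisable acetyl-bearing C14 of the endo/exo mixture into the trans-diequatorial 14R isomer.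

Step 15
Reactants: 28 tricyclic methyl ketone
Product: 29 tricyclic isopropenyl enol ether (1S,2S,3S,4R,6Z,9S,14R)
Conditions: Ph3PCH3Br, KOtBu, THF, 0 °C to rt
Reagents that add atoms: methyltriphenylphosphonium bromide, C[P+](c1ccccc1)(c1ccccc1)c1ccccc1.[Br-]
Why: Wittig methylenation of the only carbonyl group converts the acetyl group into the isopropenyl group (C15=C16), the thermodynamically settled C14 centre being unaffected.

Step 16
Reactants: 29 enol ether
Product: 30 tricyclic C11 ketone (1S,2S,3S,4R,6Z,9S,10R,14R)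
Conditions: 1 M aq. HCl, THF, 0 °C to rt
Reagents that add atoms: water, O
Why: acid hydrolysis of the enol ether, in which protonation at C10 from the convex face gives the cis ring fusion (10R), also the thermodynamic outcome at this ketone-adjacent centre.

Step 17
Reactants: 30 ketone
Product: 31 tricyclic tertiary alcohol (1S,2S,3S,4R,6Z,9S,10R,11R,14R)
Conditions: MeMgBr, THF, −78 to 0 °C
Reagents that add atoms: methylmagnesium bromide, C[Mg]Br
Why: Grignard addition to the cyclohexanone along the axial trajectory on the convex face, anti to the axial C10–C9 bond, puts the methyl cis to H10 and the hydroxyl on the side of C9 (11R).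

Step 18
Reactants: 31 diene alcohol
Product: 33 primary alcohol (15R; 16-hydroxy), via B-alkyl-9-borabicyclononane 32 (not isolated)
Conditions: 9-BBN, THF, 0 °C to rt; then NaOH, H2O2, 0 °C
Reagents that add atoms: hydrogen peroxide, OO
Why: hydroboration–oxidation with a bulky borane reacts only at the 1,1-disubstituted olefin, and attack on the conformer with C14–H eclipsing C15=C16 from the face anti to C1 should set C15 as R.

Step 19
Reactants: 33 primary alcohol
Product: 34 16-O-TBS ether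
Conditions: TBSCl, imidazole, CH2Cl2, 0 °C
Reagents that add atoms: tert-butyldimethylsilyl chloride, CC(C)(C)[Si](C)(C)Cl
Why: selective silylation of the primary hydroxyl, the tertiary C11 hydroxyl being inert to TBSCl.

Step 20
Reactants: 34 silyl ether
Product: 35 (6S,7R)-6,7-epoxide
Conditions: mCPBA, NaHCO3, CH2Cl2, −20 to 0 °C
Reagents that add atoms: 3-chloroperoxybenzoic acid, O=C(OO)c1cccc(Cl)c1
Why: Prilezhaev epoxidation of the only remaining olefin from its exposed exo face, anti to the C3 oxygen, stereospecifically gives the cis-epoxide.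

Step 21
Reactants: 35 epoxide
Product: 36 (6S)-6-hydroxy-7-methylene allylic alcohol
Conditions: Et2Al(NC9H18) [diethylaluminium 2,2,6,6-tetramethylpiperidide] (4 equiv), toluene, 0 °C
Reagents that add atoms: none
Why: aluminium amide-mediated syn-elimination of the epoxide breaks the tertiary C7–O bond and removes a proton from the C7 methyl group, which lies cis to the epoxide hydrogen and is the least hindered, giving the exocyclic methylene with retention at C6.

Step 22
Reactants: 36 allylic alcohol; 37 butanoic acid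
Product: 38 (6R)-butanoate
Conditions: PPh3, DIAD, toluene, 0 °C to rt
Reagents that add atoms: none
Why: Mitsunobu esterification displaces the activated secondary allylic oxygen by butanoate with SN2 inversion (6S to 6R) and installs the C6 ester in the same step, the tertiary C11 hydroxyl being unreactive.

Step 23
Reactants: 38 bis-silyl ether
Product: 39 triol (3-, 11- and 16-hydroxy)
Conditions: HF·pyridine, pyridine, THF, 0 °C to rt
Reagents that add atoms: none
Why: fluoride-driven desilylation under buffered acidic conditions removes the primary and the tertiary TBS group without acyl cleavage or migration of the butanoate.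

Step 24
Reactants: 39 triol
Product: 40 hydroxy acid (C16 carboxylic acid)
Conditions: TEMPO (cat.), PhI(OAc)2, MeCN/pH 7 buffer, rt
Reagents that add atoms: water, O
Why: oxoammonium oxidation is selective for the primary alcohol, which is taken through the aldehyde hydrate to the acid, while the tertiary alcohols, PMB ether, ester and exocyclic olefin are not affected.

Step 25
Reactants: 40 hydroxy acid
Product: 42 seven-membered lactone (4-O-PMB, 6-butanoate), via mixed anhydride 41 (not isolated)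
Conditions: 2,4,6-Cl3C6H2COCl, Et3N, THF, rt; then DMAP, toluene, 80 °C, high dilution
Reagents that add atoms: none
Why: Yamaguchi lactonisation, in which the acylpyridinium formed from the mixed anhydride is held next to the C3 tertiary hydroxyl by the rigid tricycle and closes the seven-membered lactone, while the C11 hydroxyl, trans across the cyclohexane, cannot reach C16.

Step 26
Reactants: 42 PMB ether lactone
Product: 43 C4 alcohol
Conditions: DDQ, CH2Cl2/pH 7 buffer, 0 °C
Reagents that add atoms: none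
Why: oxidative cleavage of the electron-rich PMB ether by hydride abstraction and hydrolysis of the oxocarbenium ion frees the C4 hydroxyl without touching the esters or the olefin.

Step 27
Reactants: 43 C4 alcohol; 44 octanoyl chloride
Product: 45 target
Conditions: pyridine, DMAP (cat.), CH2Cl2, 0 °C
Reagents that add atoms: none
Why: acylation of the only secondary hydroxyl by the acid chloride, the tertiary C11 hydroxyl being too hindered to react under these conditions.

**Compound list**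

1 | methacrolein | C=C(C)C=O | starting material
2 | (−)-B-allyldiisopinocampheylborane | C=CCB([C@@H]1C[C@@H]2C[C@H]([C@H]1C)C2(C)C)[C@@H]1C[C@@H]2C[C@H]([C@H]1C)C2(C)C | starting material
3 | (S)-2-methylhexa-1,5-dien-3-yl diisopinocampheylborinate | C=CC[C@H](OB([C@@H]1C[C@@H]2C[C@H]([C@H]1C)C2(C)C)[C@@H]1C[C@@H]2C[C@H]([C@H]1C)C2(C)C)C(C)=C | intermediate
4 | (S)-2-methylhexa-1,5-dien-3-ol | C=C(C)[C@@H](O)CC=C | intermediate
5 | acryloyl chloride | C=CC(=O)Cl | starting material
6 | (S)-2-methylhexa-1,5-dien-3-yl acrylate | C=CC(=O)O[C@@H](CC=C)C(C)=C | intermediate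
7 | (S)-6-(prop-1-en-2-yl)-5,6-dihydro-2H-pyran-2-one | O=C1C=CC[C@@H](C(C)=C)O1 | intermediate
8 | (4R,6S)-4-[(4-methoxybenzyl)oxy]-6-(prop-1-en-2-yl)oxan-2-one | O=C1C[C@H](OCc2ccc(OC)cc2)C[C@@H](C(C)=C)O1 | intermediate
9 | lithium enolate of 8 | [Li+].[O-]C1=C[C@H](OCc2ccc(OC)cc2)C[C@@H](C(C)=C)O1 | intermediate
10 | (3S,4R,6S)-4-[(4-methoxybenzyl)oxy]-3-methyl-6-(prop-1-en-2-yl)oxan-2-one | O=C1[C@@H](C)[C@H](OCc2ccc(OC)cc2)C[C@@H](C(C)=C)O1 | intermediate
11 | potassium enolate of 10 | [K+].[O-]C1=C(C)[C@H](OCc2ccc(OC)cc2)C[C@@H](C(C)=C)O1 | intermediate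
12 | (3S,4R,6S)-3-hydroxy-4-[(4-methoxybenzyl)oxy]-3-methyl-6-(prop-1-en-2-yl)oxan-2-one | O=C1[C@@](C)(O)[C@H](OCc2ccc(OC)cc2)C[C@@H](C(C)=C)O1 | intermediate
13 | (3S,4R,6S)-3-[(tert-butyldimethylsilyl)oxy]-4-[(4-methoxybenzyl)oxy]-3-methyl-6-(prop-1-en-2-yl)oxan-2-one | O=C1[C@@](C)(O[Si](C)(C)C(C)(C)C)[C@H](OCc2ccc(OC)cc2)C[C@@H](C(C)=C)O1 | intermediate
14 | ethyl acetate | CCOC(C)=O | starting material
15 | ethyl 2-[(3S,4R,6S)-2-hydroxy-3-(TBS-oxy)-4-(PMB-oxy)-3-methyl-6-(prop-1-en-2-yl)oxan-2-yl]acetate (lactol, anomer mixture) | CCOC(=O)CC1(O)O[C@H](C(C)=C)C[C@@H](OCc2ccc(OC)cc2)[C@]1(C)O[Si](C)(C)C(C)(C)C | intermediate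
16 | ethyl 2-[(2S,3S,4R,6S)-3-[(tert-butyldimethylsilyl)oxy]-4-[(4-methoxybenzyl)oxy]-3-methyl-6-(prop-1-en-2-yl)oxan-2-yl]acetate | CCOC(=O)C[C@@H]1O[C@H](C(C)=C)C[C@@H](OCc2ccc(OC)cc2)[C@]1(C)O[Si](C)(C)C(C)(C)C | intermediate
17 | 2-[(2S,3S,4R,6S)-3-(TBS-oxy)-4-(PMB-oxy)-3-methyl-6-(prop-1-en-2-yl)oxan-2-yl]acetic acid | OC(=O)C[C@@H]1O[C@H](C(C)=C)C[C@@H](OCc2ccc(OC)cc2)[C@]1(C)O[Si](C)(C)C(C)(C)C | intermediate
18 | isobutyl carbonic mixed anhydride of 17 | CC(C)COC(=O)OC(=O)C[C@@H]1O[C@H](C(C)=C)C[C@@H](OCc2ccc(OC)cc2)[C@]1(C)O[Si](C)(C)C(C)(C)C | intermediate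
19 | 1-diazo-3-[(2S,3S,4R,6S)-3-(TBS-oxy)-4-(PMB-oxy)-3-methyl-6-(prop-1-en-2-yl)oxan-2-yl]propan-2-one | [N-]=[N+]=CC(=O)C[C@@H]1O[C@H](C(C)=C)C[C@@H](OCc2ccc(OC)cc2)[C@]1(C)O[Si](C)(C)C(C)(C)C | intermediate
20 | bicyclic oxonium ylide (tetrahydrofuran-3-one fused to the tetrahydropyran through O+ and C2; carbanion at C9) | O=C1C[C@H]2[C@@](C)(O[Si](C)(C)C(C)(C)C)[C@H](OCc3ccc(OC)cc3)C[C@@H](C(C)=C)[O+]2[CH-]1 | intermediate
21 | (1S,2S,3R,5Z,8S)-2-[(tert-butyldimethylsilyl)oxy]-3-[(4-methoxybenzyl)oxy]-2,6-dimethyl-11-oxabicyclo[6.2.1]undec-5-en-9-one | C/C1=C/C[C@@H](OCc3ccc(OC)cc3)[C@](C)(O[Si](C)(C)C(C)(C)C)[C@@H]2CC(=O)[C@H](C1)O2 | intermediate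
22 | sodium enolate of 21 (C1=C10) | [Na+].C/C1=C/C[C@@H](OCc3ccc(OC)cc3)[C@](C)(O[Si](C)(C)C(C)(C)C)[C@@H]2C=C([O-])[C@H](C1)O2 | intermediate
23 | (1S,2S,3R,5Z,8S)-2-(TBS-oxy)-3-(PMB-oxy)-2,6-dimethyl-11-oxabicyclo[6.2.1]undeca-5,9-dien-9-yl trifluoromethanesulfonate | C/C1=C/C[C@@H](OCc3ccc(OC)cc3)[C@](C)(O[Si](C)(C)C(C)(C)C)[C@@H]2C=C(OS(=O)(=O)C(F)(F)F)[C@H](C1)O2 | intermediate
24 | tributyl(1-ethoxyvinyl)stannane | CCCC[Sn](CCCC)(CCCC)C(=C)OCC | starting material
25 | (1S,2S,3R,5Z,8S)-9-(1-ethoxyvinyl)-2-(TBS-oxy)-3-(PMB-oxy)-2,6-dimethyl-11-oxabicyclo[6.2.1]undeca-5,9-diene | C/C1=C/C[C@@H](OCc3ccc(OC)cc3)[C@](C)(O[Si](C)(C)C(C)(C)C)[C@@H]2C=C(C(=C)OCC)[C@H](C1)O2 | intermediate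
26 | methyl vinyl ketone | C=CC(C)=O | starting material
27 | Diels–Alder adduct as C14 epimer mixture (14-acetyl, 11-ethoxy, 10(11)-ene) | C/C1=C/C[C@@H](OCc4ccc(OC)cc4)[C@](C)(O[Si](C)(C)C(C)(C)C)[C@@H]2[C@H]3C(C(C)=O)CCC(OCC)=C3[C@H](C1)O2 | intermediate
28 | (1S,2S,3S,4R,6Z,9S,14R)-14-acetyl-11-ethoxy-3-(TBS-oxy)-4-(PMB-oxy)-3,7-dimethyl tricycle (O1 bridge C2–C9; olefins C6=C7 and C10=C11) | C/C1=C/C[C@@H](OCc4ccc(OC)cc4)[C@](C)(O[Si](C)(C)C(C)(C)C)[C@@H]2[C@H]3[C@H](C(C)=O)CCC(OCC)=C3[C@H](C1)O2 | intermediate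
29 | (1S,2S,3S,4R,6Z,9S,14R)-11-ethoxy-14-(prop-1-en-2-yl) tricycle (otherwise as 28) | C/C1=C/C[C@@H](OCc4ccc(OC)cc4)[C@](C)(O[Si](C)(C)C(C)(C)C)[C@@H]2[C@H]3[C@H](C(C)=C)CCC(OCC)=C3[C@H](C1)O2 | intermediate
30 | (1S,2S,3S,4R,6Z,9S,10R,14R)-11-oxo-14-(prop-1-en-2-yl) tricycle (cis-fused; 3-OTBS, 4-OPMB) | C/C1=C/C[C@@H](OCc4ccc(OC)cc4)[C@](C)(O[Si](C)(C)C(C)(C)C)[C@@H]2[C@H]3[C@H](C(C)=C)CCC(=O)[C@H]3[C@H](C1)O2 | intermediate
31 | (1S,2S,3S,4R,6Z,9S,10R,11R,14R)-11-hydroxy-11-methyl-14-(prop-1-en-2-yl) tricycle (3-OTBS, 4-OPMB) | C/C1=C/C[C@@H](OCc4ccc(OC)cc4)[C@](C)(O[Si](C)(C)C(C)(C)C)[C@@H]2[C@H]3[C@H](C(C)=C)CC[C@@](C)(O)[C@H]3[C@H](C1)O2 | intermediate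
32 | B-alkyl-9-borabicyclo[3.3.1]nonane adduct of 31 (boron on C16) | C/C1=C/C[C@@H](OCc4ccc(OC)cc4)[C@](C)(O[Si](C)(C)C(C)(C)C)[C@@H]2[C@H]3[C@H]([C@@H](C)CB4C5CCCC4CCC5)CC[C@@](C)(O)[C@H]3[C@H](C1)O2 | intermediate
33 | (1S,2S,3S,4R,6Z,9S,10R,11R,14S,15R)-16-hydroxy tricyclic diol (3-OTBS, 4-OPMB, 11-OH) | C/C1=C/C[C@@H](OCc4ccc(OC)cc4)[C@](C)(O[Si](C)(C)C(C)(C)C)[C@@H]2[C@H]3[C@H]([C@@H](C)CO)CC[C@@](C)(O)[C@H]3[C@H](C1)O2 | intermediate
34 | 16-O-TBS ether of 33 | C/C1=C/C[C@@H](OCc4ccc(OC)cc4)[C@](C)(O[Si](C)(C)C(C)(C)C)[C@@H]2[C@H]3[C@H]([C@@H](C)CO[Si](C)(C)C(C)(C)C)CC[C@@](C)(O)[C@H]3[C@H](C1)O2 | intermediate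
35 | (6S,7R)-6,7-epoxide of 34 | C[C@]12O[C@H]1C[C@@H](OCc5ccc(OC)cc5)[C@](C)(O[Si](C)(C)C(C)(C)C)[C@@H]3[C@H]4[C@H]([C@@H](C)CO[Si](C)(C)C(C)(C)C)CC[C@@](C)(O)[C@H]4[C@H](C2)O3 | intermediate
36 | (6S)-6-hydroxy-7-methylene allylic alcohol (3,16-bis-OTBS, 4-OPMB, 11-OH) | C=C1[C@@H](O)C[C@@H](OCc4ccc(OC)cc4)[C@](C)(O[Si](C)(C)C(C)(C)C)[C@@H]2[C@H]3[C@H]([C@@H](C)CO[Si](C)(C)C(C)(C)C)CC[C@@](C)(O)[C@H]3[C@H](C1)O2 | intermediate
37 | butanoic acid | CCCC(=O)O | starting material
38 | (6R)-6-butanoate (3,16-bis-OTBS, 4-OPMB, 11-OH) | C=C1[C@H](OC(=O)CCC)C[C@@H](OCc4ccc(OC)cc4)[C@](C)(O[Si](C)(C)C(C)(C)C)[C@@H]2[C@H]3[C@H]([C@@H](C)CO[Si](C)(C)C(C)(C)C)CC[C@@](C)(O)[C@H]3[C@H](C1)O2 | intermediate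
39 | 3,11,16-triol (6-butanoate, 4-OPMB) | C=C1[C@H](OC(=O)CCC)C[C@@H](OCc4ccc(OC)cc4)[C@](C)(O)[C@@H]2[C@H]3[C@H]([C@@H](C)CO)CC[C@@](C)(O)[C@H]3[C@H](C1)O2 | intermediate
40 | (15R)-C16 carboxylic acid (3,11-diol, 6-butanoate, 4-OPMB) | C=C1[C@H](OC(=O)CCC)C[C@@H](OCc4ccc(OC)cc4)[C@](C)(O)[C@@H]2[C@H]3[C@H]([C@@H](C)C(=O)O)CC[C@@](C)(O)[C@H]3[C@H](C1)O2 | intermediate
41 | 2,4,6-trichlorobenzoic mixed anhydride of 40 | C=C1[C@H](OC(=O)CCC)C[C@@H](OCc4ccc(OC)cc4)[C@](C)(O)[C@@H]2[C@H]3[C@H]([C@@H](C)C(=O)OC(=O)c5c(Cl)cc(Cl)cc5Cl)CC[C@@](C)(O)[C@H]3[C@H](C1)O2 | intermediate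
42 | (1S,2S,3S,4R,6R,9S,10R,11R,14R,15R)-4-O-PMB-4-deoctanoyl derivative of the target (lactone C16–O–C3 closed) | C=C1C[C@@H]2O[C@H]3[C@H]4[C@@H](CC[C@@](C)(O)[C@H]42)[C@@H](C)C(=O)O[C@@]3(C)[C@H](OCc5ccc(OC)cc5)C[C@H]1OC(=O)CCC | intermediate
43 | 4-deoctanoyl derivative of the target (4-hydroxy lactone) | C=C1C[C@@H]2O[C@H]3[C@H]4[C@@H](CC[C@@](C)(O)[C@H]42)[C@@H](C)C(=O)O[C@@]3(C)[C@H](O)C[C@H]1OC(=O)CCC | intermediate
44 | octanoyl chloride | CCCCCCCC(=O)Cl | starting material
45 | target | C=C1C[C@@H]2O[C@H]3[C@H]4[C@@H](CC[C@@](C)(O)[C@H]42)[C@@H](C)C(=O)O[C@@]3(C)[C@H](OC(=O)CCCCCCC)C[C@H]1OC(=O)CCC | target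

**Totals**

Total step count: 27. Longest linear sequence: 27 steps (from methacrolein 1).

**Steps most likely to fail, with fallbacks**

Step 25. The process at risk is slow acylation of the tertiary C3 hydroxyl, which would let oligomerisation compete, or epimerisation at C15 through a ketene formed from the activated acid. The fallback sets out from triol 39 and comes back at lactone 42. Oxidation of 39 with TEMPO/PhI(OAc)2 in dry CH2Cl2 should stop at the hydroxy aldehyde F6, which is in equilibrium with the seven-membered lactol F7 closed by the C3 hydroxyl. Oxidation of the lactol (Ag2CO3 on Celite in refluxing benzene, or the same TEMPO system) should give 42 without any activated acyl intermediate.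

Step 22. The process at risk is SN2' attack or elimination instead of clean inversion at the hindered allylic carbon, or a facial course of step 20 other than the one assumed. The fallback sets out from allylic alcohol 36 and comes back at butanoate 38. Dess–Martin oxidation gives the α-methylene ketone F4. Corey–Bakshi–Shibata reduction ((S)-methyl oxazaborolidine, BH3·SMe2, with the alkenyl group as the larger substituent) should give the (6R)-allylic alcohol F5 under reagent control, so the result no longer depends on the substrate bias. Steglich esterification of F5 with butanoic acid 37 (EDC·HCl, DMAP) proceeds with retention and gives 38.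

Step 11. The process at risk is capture of the unstabilised carbenoid by the C3 silyl ether oxygen, C–H insertion, or a [1,2]-shift of the ylide. The fallback sets out from acid 17 and comes back at ketone 21. Acid 17 is homologated with carbonyldiimidazole and Mg(O2CCH2CO2Et)2 to the β-keto ester F1. Diazo transfer with 4-acetamidobenzenesulfonyl azide and Et3N gives the 2-diazo-3-keto ester F2. Its stabilised acceptor/acceptor carbenoid (Rh2(OAc)4 or Cu(hfacac)2, CH2Cl2) is more discriminating and should undergo the same ylide formation and [2,3]-shift to the bicyclic β-keto ester F3. Krapcho dealkoxycarbonylation (LiCl, wet DMSO, 130 °C) removes the helper ester and returns 21.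

**Further compounds**

F1 | step 11 | ethyl 3-oxo-4-[(2S,3S,4R,6S)-3-(TBS-oxy)-4-(PMB-oxy)-3-methyl-6-(prop-1-en-2-yl)oxan-2-yl]butanoate | CCOC(=O)CC(=O)C[C@@H]1O[C@H](C(C)=C)C[C@@H](OCc2ccc(OC)cc2)[C@]1(C)O[Si](C)(C)C(C)(C)C
F2 | step 11 | ethyl 2-diazo-3-oxo-4-[(2S,3S,4R,6S)-3-(TBS-oxy)-4-(PMB-oxy)-3-methyl-6-(prop-1-en-2-yl)oxan-2-yl]butanoate | CCOC(=O)C(=[N+]=[N-])C(=O)C[C@@H]1O[C@H](C(C)=C)C[C@@H](OCc2ccc(OC)cc2)[C@]1(C)O[Si](C)(C)C(C)(C)C
F3 | step 11 | ethyl (5Z)-2-(TBS-oxy)-3-(PMB-oxy)-2,6-dimethyl-9-oxo-11-oxabicyclo[6.2.1]undec-5-ene-8-carboxylate (8-ethoxycarbonyl derivative of 21) | C/C1=C/C[C@@H](OCc3ccc(OC)cc3)[C@](C)(O[Si](C)(C)C(C)(C)C)[C@@H]2CC(=O)[C@](C(=O)OCC)(C1)O2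
F4 | step 22 | 6-oxo-7-methylene tricyclic ketone (3,16-bis-OTBS, 4-OPMB, 11-OH) | C=C1C(=O)C[C@@H](OCc4ccc(OC)cc4)[C@](C)(O[Si](C)(C)C(C)(C)C)[C@@H]2[C@H]3[C@H]([C@@H](C)CO[Si](C)(C)C(C)(C)C)CC[C@@](C)(O)[C@H]3[C@H](C1)O2
F5 | step 22 | (6R)-6-hydroxy-7-methylene allylic alcohol (C6 epimer of 36) | C=C1[C@H](O)C[C@@H](OCc4ccc(OC)cc4)[C@](C)(O[Si](C)(C)C(C)(C)C)[C@@H]2[C@H]3[C@H]([C@@H](C)CO[Si](C)(C)C(C)(C)C)CC[C@@](C)(O)[C@H]3[C@H](C1)O2
F6 | step 25 | (15R)-C16 hydroxy aldehyde (3,11-diol, 6-butanoate, 4-OPMB) | C=C1[C@H](OC(=O)CCC)C[C@@H](OCc4ccc(OC)cc4)[C@](C)(O)[C@@H]2[C@H]3[C@H]([C@@H](C)C=O)CC[C@@](C)(O)[C@H]3[C@H](C1)O2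
F7 | step 25 | seven-membered lactol (C16 hemiacetal with O3, epimer mixture at C16) | C=C1C[C@@H]2O[C@H]3[C@H]4[C@@H](CC[C@@](C)(O)[C@H]42)[C@@H](C)C(O)O[C@@]3(C)[C@H](OCc5ccc(OC)cc5)C[C@H]1OC(=O)CCC
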